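## Structural features

The target is an 8-O-4′ neolignan: two trioxygenated benzene rings joined by the three-carbon chain C7–C8–C9 and one ether oxygen. Ring A (4-hydroxy-3,5-dimethoxyphenyl) sits on the carbinol carbon C7. C8 carries the methyl group C9 and the ether oxygen to C4′ of ring B, which has two flanking methoxy groups and an (E)-prop-1-enyl group para to the ether. C7 (R) and C8 (S) are adjacent, are the only stereocentres, and stand in the erythro relation. Fragile points are the free phenol para to a benzylic alcohol (quinone methide formation under acid or hot base would scramble C7), the electron-rich styrenyl double bond, and the β-aryloxy arrangement, which lets ring B leave as aryloxide from any carbanion-like or metalated C7. The skeleton is simple; the real difficulty is controlling two contiguous oxygen-bearing centres in an open chain, in both the relative and the absolute sense, beside a di-ortho-substituted aryl ether. The key step uses the fact that the C7–O(H) and C8–H bonds are syn across C7–C8 when ring A and the ring B oxygen are cis, so a (Z)-enol ether C7=C8 maps onto the erythro alcohol by syn addition of H and OH.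

## Logic of the disconnections

**15 ⇒ 14.** The O–Si bond on the ring A oxygen is made first and broken last. The phenolic O–H would quench amide bases and boranes, and as a phenoxide para to C7 it opens the quinone methide path. Nothing is gained in skeleton, but every later step becomes possible. The demand is that the final cleavage be buffered, so that C7 and the propenyl group are untouched.

**14 ⇒ 12 + 13.** The bond between ring B and the propenyl carbon (C1′–C7′) is cut. A styrenyl alkene would compete for the borane in the key step, whereas the bromine of 12 is inert to it and serves as a coupling handle. 13 brings the three carbons with the E geometry already in place. The forward coupling must retain that geometry and tolerate the free C7 hydroxyl and the aryl silyl ether without base-induced epimerisation.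

**12 ⇒ 10 (key disconnection).** The C7–O and C8–H bonds are removed together, which turns two stereocentres into one alkene geometry. The forward step must place boron on C7, add to one face only, start from geometrically pure 10, and oxidise 11 before it can lose the ring B aryloxide.

**10 ⇒ 9.** The C7=C8 double bond is traced back to a C7 hydroxyl and a C8 diphenylphosphoryl group. The syn-specific loss of phosphinate converts a relative configuration, which can be purified, into an alkene geometry, which is hard to purify. The demand is diastereomerically pure 9 and no reversal of the addition during the elimination.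

**9 ⇒ 7 + 2.** The C7–C8 bond is cut at a carbonyl addition of 8 to 2. This splits the molecule into two one-ring halves of similar size. The addition must be quenched cold, and its diastereomers separated.

**7 ⇒ 5.** The C8–C9 bond is cut. Because 4 supplies only one carbon between oxygen and phosphorus, the methyl group has to be added by alkylation of 6. The base must not attack the aryl bromide, and only one methyl may enter.

**5 ⇒ 3 + 4.** The O–C8 bond is cut at the stage where C8 is still a primary carbon. The hindered aryl ether is thus formed by a simple displacement, not on a secondary carbon late in the route. The demand is forcing SN2 conditions at an α-phosphoryl carbon.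

**2 ⇒ 1.** The O–Si bond is cut, as for 15; the forward step is a routine silylation of a flanked phenol.

## Other disconnections considered

**Alternative 1:** The cut is the aryl ether bond O–C4′ on the ring B side, leaving C8–O intact.
- **Forward key step:** the potassium alkoxide of the O7-protected anti diol A2, made with KN(SiMe3)2, would attack 4-fluoro-3,5-dimethoxybenzaldehyde A3 at the fluorine-bearing carbon. Loss of fluoride from the Meisenheimer adduct would give the formyl ether A1.
- **In favour:** C8 is never a reacting centre, so its configuration is retained. Both stereocentres are made beforehand by chemistry that can be verified on a small molecule, and no intermediate can expel aryloxide. On stereochemical security this plan is the better one.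
- **Against:** A2 must be made as the anti diol with its two secondary hydroxyls told apart, which costs several steps. The fluorine of A3 lies between two methoxy groups and is activated by a single para formyl group, so a hindered secondary alkoxide may react slowly or add to the aldehyde. The formyl group of A1 must then become the E-propenyl group by an olefination of uncertain E selectivity. Finally two SEM groups must be removed under conditions that endanger the benzylic alcohol.
- **Comparison:** both key steps are mechanistically clean (addition–elimination versus concerted syn addition) and the two plans are equal in convergence. The alternative is longer by an estimated three to five steps and reopens the alkene geometry question, which the chosen plan settles with a stereoretentive coupling.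

**Alternative 2:** The cut is the C7–H bond of the carbinol, with C8 set by equilibration.
- **Forward key step:** the racemic ketone A5 would be hydrogenated with RuCl2(xyl-BINAP)(DAIPEN), KOtBu and H2 in 2-propanol to the erythro alcohol A4. The base interconverts the C8 enantiomers through the enolate, and the chiral ruthenium hydride reduces one of them faster.
- **In favour:** A5 should be reachable in two or three steps by α-halogenation and phenoxide displacement. The catalyst reduces C=O in the presence of C=C, so the propenyl group can be present from the start and no placeholder or coupling is needed. The chiral element is catalytic. On step economy and on use of the chiral reagent this plan is the better one, and it equals the chosen plan in setting both centres in one step.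
- **Against:** the erythro or threo outcome is not fixed by the mechanism but by the fit of each C8 epimer to the catalyst, which would have to be found. Enolisation must outrun reduction in a strongly basic medium. The methoxymethyl group of A4 needs acid for removal, which threatens the para-oxygenated benzylic alcohol and the propenyl group; a silyl group would cure this.
- **Comparison:** in the chosen plan the relative configuration follows from alkene geometry and syn addition, and only the absolute sense depends on the reagent. In the alternative both depend on catalyst control. If that control were adequate, the alternative would be the shorter and more elegant route.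

**Alternative 3:** The cut is the C7–C8 bond.
- **Forward key step:** the (Z)-silyl ketene thioacetal A7 of the ring B aryloxyacetate would add to 2 under Sn(OTf)2 (divalent tin), a chiral proline-derived diamine and Bu2Sn(OAc)2 to give the anti thioester A6.
- **In favour:** two achiral fragments are joined and both stereocentres are set in the bond-forming step. This is better than the chosen plan in convergence and equal to it in stereocentres per step. The propenyl group is tolerated, so no placeholder is needed.
- **Against:** C9 arrives as a thioester and must be taken down to a methyl group (reduction, selective sulfonylation, hydride displacement, probably with temporary protection of the C7 hydroxyl). That is three or four steps during which the β-aryloxy alcohol can cyclise or eliminate. Stoichiometric tin triflate and an organotin additive run against the safety aim. The anti preference is established for small α-alkoxy groups, and the bulky 2,6-dimethoxyaryloxy group is untested for both syn/anti and enantioselectivity.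
- **Comparison:** the alternative relies on reagent control in an open transition state. The chosen plan relies on a concerted syn addition to a defined alkene for the relative configuration. The overall step counts are expected to be similar, with the alternative carrying the heavier reagent burden.

Key step: step 6

Remark on the chemistry: the facial sense of the borane is carried over from its established behaviour towards trisubstituted aryl alkenes, which points to the reagent from (−)-α-pinene for 7R. Racemic 7 and 9 are drawn as one enantiomer. The structures of 10, 12 and 15 were checked and need no correction; the one-carbon unit 4 makes an added C-methylation (step 3) necessary.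

## Route

Step 1
Reactants: 1 syringaldehyde (4-hydroxy-3,5-dimethoxybenzaldehyde)
Product: 2 3,5-dimethoxy-4-(triisopropylsilyloxy)benzaldehyde
Conditions: iPr3SiCl, imidazole, DMF, 25 °C
Reagents that add atoms: chlorotriisopropylsilane, CC(C)[Si](Cl)(C(C)C)C(C)C
Why: Silylation of the phenol through the N-silylimidazolium species. The triisopropylsilyl ether is chosen because it should withstand amide bases, borane, perborate and aqueous phosphate and still leave with fluoride.

Step 2
Reactants: 3 4-bromo-2,6-dimethoxyphenol; 4 (chloromethyl)diphenylphosphine oxide
Product: 5 [(4-bromo-2,6-dimethoxyphenoxy)methyl]diphenylphosphine oxide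
Conditions: Cs2CO3, NaI (cat.), DMSO, 100 °C
Reagents that add atoms: none
Why: Williamson ether synthesis: the caesium phenoxide of 3 displaces chloride from 4 by SN2. The α-phosphoryl carbon is a sluggish electrophile, hence iodide catalysis, a dipolar aprotic solvent and heat; the aryl bromide is inert under these conditions.

Step 3
Reactants: 5 [(4-bromo-2,6-dimethoxyphenoxy)methyl]diphenylphosphine oxide
Product: 7 rac-[1-(4-bromo-2,6-dimethoxyphenoxy)ethyl]diphenylphosphine oxide, via α-lithio phosphine oxide 6 (not isolated)
Conditions: LiN(iPr)2, THF, −78 °C; MeI, −78 → 0 °C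
Reagents that add atoms: iodomethane, CI
Why: The methylene between oxygen and the phosphoryl group is deprotonated by the amide base, which unlike an alkyllithium does not exchange with the aryl bromide, and 6 is C-methylated by SN2. This is the standard alkylation of an α-alkoxy phosphine oxide anion; one equivalent of base limits it to a single methyl group.

Step 4
Reactants: 7 rac-[1-(4-bromo-2,6-dimethoxyphenoxy)ethyl]diphenylphosphine oxide; 2 3,5-dimethoxy-4-(triisopropylsilyloxy)benzaldehyde
Product: 9 (1R*,2R*)-2-(4-bromo-2,6-dimethoxyphenoxy)-1-[3,5-dimethoxy-4-(triisopropylsilyloxy)phenyl]-2-(diphenylphosphoryl)propan-1-ol (racemic), via tertiary α-lithio phosphine oxide 8 (not isolated)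
Conditions: LiN(iPr)2, THF, −78 °C; then 2, −78 °C; AcOH, −78 °C; chromatographic separation of the diastereomers
Reagents that add atoms: none
Why: Horner–Wittig addition: carbanion 8 adds to the aldehyde of 2 to give a lithium alkoxide that does not eliminate at −78 °C, and cold protonation freezes the kinetic mixture. Both stereocentres arise here without reliable control, so the (1R*,2R*) isomer is isolated by chromatography or crystallisation; it is the one in which P and O eclipse when ring A eclipses the aryloxy group.

Step 5
Reactants: 9 (1R*,2R*)-2-(4-bromo-2,6-dimethoxyphenoxy)-1-[3,5-dimethoxy-4-(triisopropylsilyloxy)phenyl]-2-(diphenylphosphoryl)propan-1-ol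
Product: 10 5-bromo-2-{[(1Z)-1-[3,5-dimethoxy-4-(triisopropylsilyloxy)phenyl]prop-1-en-2-yl]oxy}-1,3-dimethoxybenzene (Z enol ether; ring A cis to the aryloxy group)
Conditions: KN(SiMe3)2, THF, 0 → 25 °C
Reagents that add atoms: none
Why: Horner–Wittig elimination: the potassium alkoxide attacks phosphorus and diphenylphosphinate leaves through a four-membered syn transition state, so the (1R*,2R*) configuration of 9 is transcribed into the Z geometry. The stereocentres of 9 disappear, so its racemic nature does not matter; a soluble non-nucleophilic amide base replaces pyrophoric metal hydrides.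

Step 6
Reactants: 10 5-bromo-2-{[(1Z)-1-[3,5-dimethoxy-4-(triisopropylsilyloxy)phenyl]prop-1-en-2-yl]oxy}-1,3-dimethoxybenzene
Product: 12 (1R,2S)-2-(4-bromo-2,6-dimethoxyphenoxy)-1-[3,5-dimethoxy-4-(triisopropylsilyloxy)phenyl]propan-1-ol, via benzylic alkyl(isopinocampheyl)borane 11 (not isolated)
Conditions: (IpcBH2)2·TMEDA [from (−)-α-pinene], BF3·OEt2, THF, 25 °C, filter; then 10, THF, −25 °C; NaBO3·4H2O, H2O, 0 → 25 °C
Reagents that add atoms: sodium perborate tetrahydrate (NaBO3·4H2O), [Na+].[O-]OB=O.O.O.O.O
Why: Proposed new method: the B–H bond of the chiral monoalkylborane should add across C7=C8 of 10 in a concerted four-centre syn fashion, with boron on C7 because donation from the C8 oxygen makes C7 the nucleophilic terminus and C7 is also the less substituted carbon; the aryl group is not relied upon as a directing element, since an electron-rich ring weakens any benzylic preference, and the closest known reaction type is the asymmetric hydroboration–oxidation of trisubstituted aryl alkenes and of simple enol ethers with isopinocampheylboranes, not yet extended to an acyclic β-aryl aryloxy enol ether. No ring is formed. C8 is set relative to C7 by delivery of hydrogen to the same face as boron on the geometrically pure Z alkene, which translates into the erythro relation. C7 is set in the absolute sense by the isopinocampheyl group on boron, which differentiates the two alkene faces; by analogy with 1-arylcycloalkenes the reagent from (−)-α-pinene should attack the face leading to 7R. Perborate then replaces boron in 11 by oxygen through a 1,2-shift from boron to oxygen with retention at C7, under conditions mild enough for the aryl silyl ether. The step needs regio-, face- and chemoselectivity: the first comes from the enol ether polarisation, the second from the reagent, and the third from the bromine placeholder on ring B, which leaves no second alkene. Expulsion of the ring B aryloxide from 11 is countered by a Lewis-acid-free reagent solution (slight deficiency of BF3·OEt2, filtration), low temperature and immediate oxidation.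

Step 7
Reactants: 12 (1R,2S)-2-(4-bromo-2,6-dimethoxyphenoxy)-1-[3,5-dimethoxy-4-(triisopropylsilyloxy)phenyl]propan-1-ol; 13 (E)-prop-1-enylboronic acid
Product: 14 (1R,2S)-2-{2,6-dimethoxy-4-[(E)-prop-1-enyl]phenoxy}-1-[3,5-dimethoxy-4-(triisopropylsilyloxy)phenyl]propan-1-ol
Conditions: Pd(dppf)Cl2 (5 mol %), K3PO4, THF/H2O, 65 °C
Reagents that add atoms: none
Why: Suzuki–Miyaura coupling: oxidative addition of zerovalent palladium into the unhindered C–Br bond, transmetalation of the alkenylboronate and reductive elimination all proceed with retention of the E geometry. The mild phosphate base and moderate temperature should leave the aryl silyl ether, the free C7 hydroxyl and both stereocentres intact.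

Step 8
Reactants: 14 (1R,2S)-2-{2,6-dimethoxy-4-[(E)-prop-1-enyl]phenoxy}-1-[3,5-dimethoxy-4-(triisopropylsilyloxy)phenyl]propan-1-ol
Product: 15 4-[(1R,2S)-1-hydroxy-2-{2,6-dimethoxy-4-[(E)-prop-1-enyl]phenoxy}propyl]-2,6-dimethoxyphenol (target)
Conditions: Bu4NF, AcOH, THF, 0 °C
Reagents that add atoms: none
Why: Fluoride attacks silicon of the aryl silyl ether and releases the phenol. Acetic acid buffers the phenoxide so that no quinone methide pathway can epimerise C7; the alkene and both stereocentres are not touched.

## Compound list

1 | syringaldehyde (4-hydroxy-3,5-dimethoxybenzaldehyde) | O=Cc1cc(OC)c(O)c(OC)c1 | starting material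
2 | 3,5-dimethoxy-4-(triisopropylsilyloxy)benzaldehyde | O=Cc1cc(OC)c(O[Si](C(C)C)(C(C)C)C(C)C)c(OC)c1 | intermediate
3 | 4-bromo-2,6-dimethoxyphenol | Oc1c(OC)cc(Br)cc1OC | starting material
4 | (chloromethyl)diphenylphosphine oxide | ClCP(=O)(c1ccccc1)c1ccccc1 | starting material
5 | [(4-bromo-2,6-dimethoxyphenoxy)methyl]diphenylphosphine oxide | O=P(COc1c(OC)cc(Br)cc1OC)(c1ccccc1)c1ccccc1 | intermediate
6 | [(4-bromo-2,6-dimethoxyphenoxy)(diphenylphosphoryl)methyl]lithium | [Li]C(Oc1c(OC)cc(Br)cc1OC)P(=O)(c1ccccc1)c1ccccc1 | intermediate (not isolated)
7 | rac-[1-(4-bromo-2,6-dimethoxyphenoxy)ethyl]diphenylphosphine oxide | CC(Oc1c(OC)cc(Br)cc1OC)P(=O)(c1ccccc1)c1ccccc1 | intermediate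
8 | [1-(4-bromo-2,6-dimethoxyphenoxy)-1-(diphenylphosphoryl)ethyl]lithium | [Li]C(C)(Oc1c(OC)cc(Br)cc1OC)P(=O)(c1ccccc1)c1ccccc1 | intermediate (not isolated)
9 | (1R*,2R*)-2-(4-bromo-2,6-dimethoxyphenoxy)-1-[3,5-dimethoxy-4-(triisopropylsilyloxy)phenyl]-2-(diphenylphosphoryl)propan-1-ol (racemic; one enantiomer drawn) | C[C@@](Oc1c(OC)cc(Br)cc1OC)(P(=O)(c1ccccc1)c1ccccc1)[C@H](O)c1cc(OC)c(O[Si](C(C)C)(C(C)C)C(C)C)c(OC)c1 | intermediate
10 | 5-bromo-2-{[(1Z)-1-[3,5-dimethoxy-4-(triisopropylsilyloxy)phenyl]prop-1-en-2-yl]oxy}-1,3-dimethoxybenzene | C/C(Oc1c(OC)cc(Br)cc1OC)=C/c1cc(OC)c(O[Si](C(C)C)(C(C)C)C(C)C)c(OC)c1 | intermediate (precursor of the key step)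
11 | [(1R,2S)-2-(4-bromo-2,6-dimethoxyphenoxy)-1-[3,5-dimethoxy-4-(triisopropylsilyloxy)phenyl]propyl][(1S,2R,3S,5S)-isopinocampheyl]borane | Brc1cc(OC)c(O[C@@H](C)[C@H](B[C@H]3C[C@H]4C[C@@H]([C@@H]3C)C4(C)C)c2cc(OC)c(O[Si](C(C)C)(C(C)C)C(C)C)c(OC)c2)c(OC)c1 | intermediate (not isolated)
12 | (1R,2S)-2-(4-bromo-2,6-dimethoxyphenoxy)-1-[3,5-dimethoxy-4-(triisopropylsilyloxy)phenyl]propan-1-ol | Brc1cc(OC)c(O[C@@H](C)[C@H](O)c2cc(OC)c(O[Si](C(C)C)(C(C)C)C(C)C)c(OC)c2)c(OC)c1 | intermediate (product of the key step)
13 | (E)-prop-1-enylboronic acid | C/C=C/B(O)O | starting material
14 | (1R,2S)-2-{2,6-dimethoxy-4-[(E)-prop-1-enyl]phenoxy}-1-[3,5-dimethoxy-4-(triisopropylsilyloxy)phenyl]propan-1-ol | C/C=C/c1cc(OC)c(O[C@@H](C)[C@H](O)c2cc(OC)c(O[Si](C(C)C)(C(C)C)C(C)C)c(OC)c2)c(OC)c1 | intermediate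
15 | 4-[(1R,2S)-1-hydroxy-2-{2,6-dimethoxy-4-[(E)-prop-1-enyl]phenoxy}propyl]-2,6-dimethoxyphenol | C/C=C/c1cc(OC)c(O[C@@H](C)[C@H](O)c2cc(OC)c(O)c(OC)c2)c(OC)c1 | target

## Step count and least certain steps

Total step count: 8. Longest linear sequence: 7 steps (steps 2 to 8, from 3 to 15); step 1 is a one-step side branch.

**Step 6 (key step, labelled).** Three processes are most likely to go wrong:
- expulsion of the ring B aryloxide from 11 before oxidation, by syn or Lewis-acid-assisted β-elimination, followed by hydroboration of the arylpropene so formed;
- slow addition to a hindered and only moderately nucleophilic aryl enol ether at the low temperature that the first point requires;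
- insufficient or reversed facial selectivity, because the sense is extrapolated from other alkenes.

A reversed sense would be met with the enantiomeric borane and checked on 12 by Mosher ester analysis. The fallback uses known chemistry, sets out from 3 and comes back at 12. Mitsunobu etherification of 3 with methyl (R)-lactate (PPh3, diisopropyl azodicarboxylate, THF, 0 °C) should give, with inversion, methyl (2S)-2-(4-bromo-2,6-dimethoxyphenoxy)propanoate F1. Half-reduction with iBu2AlH in toluene at −78 °C should give (2S)-2-(4-bromo-2,6-dimethoxyphenoxy)propanal F2. Separately 3 is silylated (iPr3SiCl, imidazole) to (4-bromo-2,6-dimethoxyphenoxy)triisopropylsilane F3, which n-BuLi at −78 °C converts into [3,5-dimethoxy-4-(triisopropylsilyloxy)phenyl]lithium F4. Addition of F4 to F2 at −78 °C under Felkin–Anh control (aryloxy group anti to the incoming nucleophile) should favour the anti adduct, which is 12; incomplete selectivity would be handled by chromatography.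

**Step 4.** The likely problem is poor or adverse diastereoselectivity in the addition of the tertiary carbanion, together with partial reversal of the addition before the quench, so that too little of the (1R*,2R*) isomer is obtained. The fallback sets out from 7 and 2 and comes back at 9. The addition is run as before but the diastereomers are not separated. The mixture of 9 and (1R*,2S*)-2-(4-bromo-2,6-dimethoxyphenoxy)-1-[3,5-dimethoxy-4-(triisopropylsilyloxy)phenyl]-2-(diphenylphosphoryl)propan-1-ol F5 is oxidised with Dess–Martin periodinane to the single racemic ketone 2-(4-bromo-2,6-dimethoxyphenoxy)-1-[3,5-dimethoxy-4-(triisopropylsilyloxy)phenyl]-2-(diphenylphosphoryl)propan-1-one F6. F6 is reduced under chelation control (NaBH4, CeCl3·7H2O, EtOH, −78 °C). A six-membered chelate between P=O and C=O should expose the carbonyl face anti to the bulky aryloxy group on C8 and so favour 9.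

**Step 5.** The likely problem is fragmentation of the potassium alkoxide back to aldehyde and phosphine oxide anion in competition with the syn elimination. Recombination would then erode the Z purity on which the erythro relation depends. The fallback sets out from 2 and 3 and comes back at 10 without any alkoxide intermediate. Corey–Fuchs dibromo-olefination of 2 (CBr4, PPh3, CH2Cl2, 0 °C) gives [4-(2,2-dibromoethenyl)-2,6-dimethoxyphenoxy]triisopropylsilane F7. Trans-selective Negishi monomethylation (MeZnCl, Pd(DPEphos)Cl2, THF) replaces the bromine trans to ring A and leaves {4-[(Z)-2-bromoprop-1-enyl]-2,6-dimethoxyphenoxy}triisopropylsilane F8. Copper-catalysed O-alkenylation of 3 with F8 (CuI, N,N-dimethylglycine, Cs2CO3, toluene, 90 °C) should proceed with retention of geometry to give 10. The electron-rich aryl bromide of 3 is expected to react much more slowly than the alkenyl bromide.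

**Step 7.** The likely problems are protodeboronation or oligomerisation of the alkenylboronic acid before transmetalation, and base-induced loss of the silyl group, which would expose a phenoxide para to C7 and open an epimerisation path. The fallback sets out from 12 and comes back at 14. Coupling of 12 with allylboronic acid pinacol ester (Pd(dppf)Cl2, CsF, THF, 65 °C) gives (1R,2S)-2-[2,6-dimethoxy-4-(prop-2-enyl)phenoxy]-1-[3,5-dimethoxy-4-(triisopropylsilyloxy)phenyl]propan-1-ol F9. Isomerisation of the allyl group into conjugation with RuHCl(CO)(PPh3)3 in toluene at 60 °C should give the thermodynamically preferred E-propenyl compound 14.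

## Further compounds

F1 | step 6 | methyl (2S)-2-(4-bromo-2,6-dimethoxyphenoxy)propanoate | COC(=O)[C@H](C)Oc1c(OC)cc(Br)cc1OC
F2 | step 6 | (2S)-2-(4-bromo-2,6-dimethoxyphenoxy)propanal | O=C[C@H](C)Oc1c(OC)cc(Br)cc1OC
F3 | step 6 | (4-bromo-2,6-dimethoxyphenoxy)triisopropylsilane | CC(C)[Si](Oc1c(OC)cc(Br)cc1OC)(C(C)C)C(C)C
F4 | step 6 | [3,5-dimethoxy-4-(triisopropylsilyloxy)phenyl]lithium | [Li]c1cc(OC)c(O[Si](C(C)C)(C(C)C)C(C)C)c(OC)c1
F5 | step 4 | (1R*,2S*)-2-(4-bromo-2,6-dimethoxyphenoxy)-1-[3,5-dimethoxy-4-(triisopropylsilyloxy)phenyl]-2-(diphenylphosphoryl)propan-1-ol (racemic; one enantiomer drawn) | C[C@](Oc1c(OC)cc(Br)cc1OC)(P(=O)(c1ccccc1)c1ccccc1)[C@H](O)c1cc(OC)c(O[Si](C(C)C)(C(C)C)C(C)C)c(OC)c1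
F6 | step 4 | rac-2-(4-bromo-2,6-dimethoxyphenoxy)-1-[3,5-dimethoxy-4-(triisopropylsilyloxy)phenyl]-2-(diphenylphosphoryl)propan-1-one | CC(Oc1c(OC)cc(Br)cc1OC)(P(=O)(c1ccccc1)c1ccccc1)C(=O)c1cc(OC)c(O[Si](C(C)C)(C(C)C)C(C)C)c(OC)c1
F7 | step 5 | [4-(2,2-dibromoethenyl)-2,6-dimethoxyphenoxy]triisopropylsilane | BrC(Br)=Cc1cc(OC)c(O[Si](C(C)C)(C(C)C)C(C)C)c(OC)c1
F8 | step 5 | {4-[(Z)-2-bromoprop-1-enyl]-2,6-dimethoxyphenoxy}triisopropylsilane | C/C(Br)=C/c1cc(OC)c(O[Si](C(C)C)(C(C)C)C(C)C)c(OC)c1
F9 | step 7 | (1R,2S)-2-[2,6-dimethoxy-4-(prop-2-enyl)phenoxy]-1-[3,5-dimethoxy-4-(triisopropylsilyloxy)phenyl]propan-1-ol | C=CCc1cc(OC)c(O[C@@H](C)[C@H](O)c2cc(OC)c(O[Si](C(C)C)(C(C)C)C(C)C)c(OC)c2)c(OC)c1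
A1 | alternative 1 | 4-{[(1R,2S)-1-{3,5-dimethoxy-4-[2-(trimethylsilyl)ethoxymethoxy]phenyl}-1-[2-(trimethylsilyl)ethoxymethoxy]propan-2-yl]oxy}-3,5-dimethoxybenzaldehyde | O=Cc1cc(OC)c(O[C@@H](C)[C@H](OCOCC[Si](C)(C)C)c2cc(OC)c(OCOCC[Si](C)(C)C)c(OC)c2)c(OC)c1
A2 | alternative 1 | (1R,2S)-1-{3,5-dimethoxy-4-[2-(trimethylsilyl)ethoxymethoxy]phenyl}-1-[2-(trimethylsilyl)ethoxymethoxy]propan-2-ol | C[C@H](O)[C@H](OCOCC[Si](C)(C)C)c1cc(OC)c(OCOCC[Si](C)(C)C)c(OC)c1
A3 | alternative 1 | 4-fluoro-3,5-dimethoxybenzaldehyde | O=Cc1cc(OC)c(F)c(OC)c1
A4 | alternative 2 | (1R,2S)-2-{2,6-dimethoxy-4-[(E)-prop-1-enyl]phenoxy}-1-[3,5-dimethoxy-4-(methoxymethoxy)phenyl]propan-1-ol | C/C=C/c1cc(OC)c(O[C@@H](C)[C@H](O)c2cc(OC)c(OCOC)c(OC)c2)c(OC)c1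
A5 | alternative 2 | rac-2-{2,6-dimethoxy-4-[(E)-prop-1-enyl]phenoxy}-1-[3,5-dimethoxy-4-(methoxymethoxy)phenyl]propan-1-one | C/C=C/c1cc(OC)c(OC(C)C(=O)c2cc(OC)c(OCOC)c(OC)c2)c(OC)c1
A6 | alternative 3 | S-ethyl (2R,3R)-2-{2,6-dimethoxy-4-[(E)-prop-1-enyl]phenoxy}-3-[3,5-dimethoxy-4-(triisopropylsilyloxy)phenyl]-3-hydroxypropanethioate | CCSC(=O)[C@H](Oc1c(OC)cc(/C=C/C)cc1OC)[C@H](O)c1cc(OC)c(O[Si](C(C)C)(C(C)C)C(C)C)c(OC)c1
A7 | alternative 3 | (Z)-[2-{2,6-dimethoxy-4-[(E)-prop-1-enyl]phenoxy}-1-(ethylsulfanyl)ethenyloxy]trimethylsilane | CCS/C(O[Si](C)(C)C)=C\Oc1c(OC)cc(/C=C/C)cc1OC
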